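**Plan**

- Labels: every intermediate carries the isochromene numbering of the target (C1 OCH2, O2, C3 dienyl-bearing, C4a and C8a ring fusion, C6 ketone, C7 methyl carbinol, C8 acetoxy carbon; side chain C1'–C7'). In the cyclohexenone ring C6 and C7 are neighbouring carbons that both derive from carbonyl groups, so the C6–C7 bond links two electrophilic carbons; it is cut by inverting the polarity of a C6 aldehyde toward a C7 methyl ketone.
- Retrosynthetic cuts in order: C6–C7; C7=O back to a silyl-protected carbinol; C4a=C5 together with the C5–C6 unit, brought in as a bromoacetate on the C8 oxygen (Reformatsky lactone that locks C6 cis to C8a and is opened again); C8a–C8 (aldol); O2–C3 (6-endo-dig hydroalkoxylation); C4–C4a (acetylide acylation); C1'=C2' and C3'=C4' (olefinations).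
- Forward: side-chain dienyne and ynone, then the pyran ring, aldol at C8a, a temporary lactone ring, its opening and adjustment to the keto enal, and finally the carbocycle.
- Stereochemistry: C5' from (S)-2-methylbutan-1-ol; C8 from Felkin addition to O-silylated (S)-lactaldehyde (from ethyl (S)-lactate, its own centre ending as the C7 ketone) and C8a from syn simple diastereoselection of a titanium enolate; C7 from substrate control in the ring closure; alkene geometry from Wittig and Horner–Wadsworth–Emmons selectivity and from the lactone ring.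

Key step: step 16

**Route**

Step 1
Reactants: 1 (S)-2-methylbutan-1-ol
Product: 3 (2E,4S)-2,4-dimethylhex-2-enal, via (S)-2-methylbutanal 2 (not isolated)
Conditions: TEMPO (cat.), PhI(OAc)2, CH2Cl2, 23 °C; then Ph3P=C(CH3)CHO, PhMe, 80 °C
Reagents that add atoms: 2-(triphenylphosphoranylidene)propanal, CC(C=O)=P(c1ccccc1)(c1ccccc1)c1ccccc1
Why: Oxoammonium-mediated oxidation stops at the aldehyde, which is olefinated at once by the stabilised formyl ylide in an E-selective Wittig reaction, so the volatile and epimerisable aldehyde is never handled and the C5' centre comes unchanged from the chiral pool.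

Step 2
Reactants: 3 (2E,4S)-2,4-dimethylhex-2-enal
Product: 4 trimethyl[(3E,5E,7S)-5,7-dimethylnona-3,5-dien-1-yn-1-yl]silane
Conditions: (EtO)2P(O)CH2C≡CSiMe3, LiN(SiMe3)2, THF, −78 → 0 °C
Reagents that add atoms: diethyl [3-(trimethylsilyl)prop-2-yn-1-yl]phosphonate, CCOP(=O)(CC#C[Si](C)(C)C)OCC
Why: Horner–Wadsworth–Emmons olefination with the pre-formed propargylic phosphonate anion should build the new disubstituted alkene with high E selectivity, and adding the enal to the anion avoids γ-deprotonation at the stereocentre.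

Step 3
Reactants: 4 trimethyl[(3E,5E,7S)-5,7-dimethylnona-3,5-dien-1-yn-1-yl]silane
Product: 5 (3E,5E,7S)-5,7-dimethylnona-3,5-dien-1-yne
Conditions: K2CO3 (cat.), MeOH, 23 °C
Reagents that add atoms: none
Why: Carbonate-catalysed methanolysis of the alkynyl C–Si bond (protodesilylation) is selective for the alkynylsilane and leaves the diene untouched.

Step 4
Reactants: 6 methyl 3-hydroxypropanoate
Product: 7 3-hydroxy-N-methoxy-N-methylpropanamide
Conditions: MeNHOMe·HCl, i-PrMgCl, THF, −20 → 0 °C
Reagents that add atoms: N,O-dimethylhydroxylamine hydrochloride, CNOC.Cl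
Why: Direct Weinreb amide formation from the ester with the magnesium amide of MeNHOMe, the free hydroxyl being carried as its magnesium alkoxide so that no protecting group is needed.

Step 5
Reactants: 5 (3E,5E,7S)-5,7-dimethylnona-3,5-dien-1-yne; 7 3-hydroxy-N-methoxy-N-methylpropanamide
Product: 10 (6E,8E,10S)-1-hydroxy-8,10-dimethyldodeca-6,8-dien-4-yn-3-one, via lithium acetylide 8 (not isolated), via magnesium alkoxide 9 (not isolated)
Conditions: 5, n-BuLi, THF, −78 °C; 7, i-PrMgCl (1 equiv), THF, −40 °C; combined, −78 → 0 °C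
Reagents that add atoms: none
Why: Acylation of the lithium acetylide by the Weinreb amide stops at the chelated tetrahedral adduct, so the ynone forms only on work-up, and pre-forming the magnesium alkoxide of the hydroxyl saves one equivalent of the acetylide.

Step 6
Reactants: 10 (6E,8E,10S)-1-hydroxy-8,10-dimethyldodeca-6,8-dien-4-yn-3-one
Product: 11 6-[(1E,3E,5S)-3,5-dimethylhepta-1,3-dien-1-yl]-2,3-dihydro-4H-pyran-4-one
Conditions: AuCl(PPh3) (5 mol %), AgOSO2CF3 (5 mol %), CH2Cl2, 23 °C
Reagents that add atoms: none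
Why: Gold-catalysed 6-endo-dig hydroalkoxylation (intramolecular oxa-Michael addition) of the β-hydroxy ynone closes the pyran ring as the vinylogous ester, since 5-exo attack would place oxygen on the non-electrophilic α-carbon.

Step 7
Reactants: 12 ethyl (S)-lactate
Product: 13 ethyl (2S)-2-[(tert-butyldimethylsilyl)oxy]propanoate
Conditions: TBSCl, imidazole, DMF, 23 °C
Reagents that add atoms: tert-butyldimethylsilyl chloride, CC(C)(C)[Si](C)(C)Cl
Why: Standard imidazole-promoted silylation of the secondary hydroxyl gives a non-chelating ether, which the facial selectivity of step 9 relies on.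

Step 8
Reactants: 13 ethyl (2S)-2-[(tert-butyldimethylsilyl)oxy]propanoate
Product: 14 (2S)-2-[(tert-butyldimethylsilyl)oxy]propanal
Conditions: i-Bu2AlH, CH2Cl2, −78 °C
Reagents that add atoms: none
Why: Partial reduction of the α-silyloxy ester at −78 °C stops at the aluminium hemiacetal and releases the aldehyde on work-up without loss of configuration, the aldehyde being used without delay.

Step 9
Reactants: 11 6-[(1E,3E,5S)-3,5-dimethylhepta-1,3-dien-1-yl]-2,3-dihydro-4H-pyran-4-one; 14 (2S)-2-[(tert-butyldimethylsilyl)oxy]propanal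
Product: 17 (3R)-3-[(1R,2S)-2-[(tert-butyldimethylsilyl)oxy]-1-hydroxypropyl]-6-[(1E,3E,5S)-3,5-dimethylhepta-1,3-dien-1-yl]-2,3-dihydro-4H-pyran-4-one, via lithium enolate 15 (not isolated), via titanium enolate 16 (not isolated)
Conditions: LiN(i-Pr)2, THF, −78 °C; ClTi(OiPr)3, −78 → −40 °C; then 14, −78 °C
Reagents that add atoms: none
Why: Aldol addition of a titanium enolate, in which kinetic deprotonation at C8a gives the cyclic enolate, its triisopropoxytitanium form is expected to add with syn simple diastereoselection (as titanium and zirconium enolates do whatever the enolate geometry) and with Felkin–Anh attack on the non-chelated α-silyloxy aldehyde, so that the (S)-aldehyde sets 8R (anti to the C7 oxygen) and the syn relationship sets 8aR.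

Step 10
Reactants: 17 (3R)-3-[(1R,2S)-2-[(tert-butyldimethylsilyl)oxy]-1-hydroxypropyl]-6-[(1E,3E,5S)-3,5-dimethylhepta-1,3-dien-1-yl]-2,3-dihydro-4H-pyran-4-one
Product: 18 (1R,2S)-2-[(tert-butyldimethylsilyl)oxy]-1-[(3R)-6-[(1E,3E,5S)-3,5-dimethylhepta-1,3-dien-1-yl]-4-oxo-3,4-dihydro-2H-pyran-3-yl]propyl bromoacetate
Conditions: BrCH2COBr, pyridine, CH2Cl2, −20 → 0 °C
Reagents that add atoms: bromoacetyl bromide, BrCC(Br)=O
Why: Acylation of the secondary hydroxyl by the acid bromide at low temperature should be faster than elimination of the β-acyloxy ketone and installs the two carbons that become C5 and C6.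

Step 11
Reactants: 18 (1R,2S)-2-[(tert-butyldimethylsilyl)oxy]-1-[(3R)-6-[(1E,3E,5S)-3,5-dimethylhepta-1,3-dien-1-yl]-4-oxo-3,4-dihydro-2H-pyran-3-yl]propyl bromoacetate
Product: 20 (8R,8aR)-8-[(1S)-1-[(tert-butyldimethylsilyl)oxy]ethyl]-3-[(1E,3E,5S)-3,5-dimethylhepta-1,3-dien-1-yl]-8,8a-dihydro-1H,6H-pyrano[3,4-c]pyran-6-one, via hydroxy lactone 19 (not isolated)
Conditions: SmI2, THF, −78 °C; then PPTS (cat.), CH2Cl2, 23 °C
Reagents that add atoms: none
Why: Samarium diiodide-promoted intramolecular Reformatsky reaction of the β-(bromoacetoxy) ketone gives the β-hydroxy δ-lactone through a chelated samarium enolate, and acid-catalysed dehydration of the tertiary, enol-ether-stabilised carbinol toward the acidic C5–H then gives the conjugated lactone, whose ring holds C6 cis to C8a.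

Step 12
Reactants: 20 (8R,8aR)-8-[(1S)-1-[(tert-butyldimethylsilyl)oxy]ethyl]-3-[(1E,3E,5S)-3,5-dimethylhepta-1,3-dien-1-yl]-8,8a-dihydro-1H,6H-pyrano[3,4-c]pyran-6-one
Product: 22 (1R,2S)-2-[(tert-butyldimethylsilyl)oxy]-1-[(3R,4E)-6-[(1E,3E,5S)-3,5-dimethylhepta-1,3-dien-1-yl]-4-{2-[methoxy(methyl)amino]-2-oxoethylidene}-3,4-dihydro-2H-pyran-3-yl]propyl acetate, via hydroxy amide 21 (not isolated)
Conditions: Me3Al, MeNHOMe·HCl, CH2Cl2, 0 → 23 °C; then Ac2O, DMAP (cat.), pyridine, 0 °C
Reagents that add atoms: N,O-dimethylhydroxylamine hydrochloride, CNOC.Cl; acetic anhydride, CC(=O)OC(C)=O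
Why: Aluminium amide aminolysis (Weinreb) opens the lactone at the C6 carbonyl with retention of the alkene geometry, and acetylation of the resulting aluminium alkoxide in the same flask caps the C8 oxygen before relactonisation can occur.

Step 13
Reactants: 22 (1R,2S)-2-[(tert-butyldimethylsilyl)oxy]-1-[(3R,4E)-6-[(1E,3E,5S)-3,5-dimethylhepta-1,3-dien-1-yl]-4-{2-[methoxy(methyl)amino]-2-oxoethylidene}-3,4-dihydro-2H-pyran-3-yl]propyl acetate
Product: 23 (1R,2S)-2-[(tert-butyldimethylsilyl)oxy]-1-[(3R,4E)-6-[(1E,3E,5S)-3,5-dimethylhepta-1,3-dien-1-yl]-4-(2-oxoethylidene)-3,4-dihydro-2H-pyran-3-yl]propyl acetate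
Conditions: Cp2Zr(H)Cl, THF, 23 °C
Reagents that add atoms: none
Why: Schwartz reagent reduces the Weinreb amide to the aldehyde through a stable zirconated hemiaminal and is known to spare acetate esters, silyl ethers and internal alkenes on the short reaction time used.

Step 14
Reactants: 23 (1R,2S)-2-[(tert-butyldimethylsilyl)oxy]-1-[(3R,4E)-6-[(1E,3E,5S)-3,5-dimethylhepta-1,3-dien-1-yl]-4-(2-oxoethylidene)-3,4-dihydro-2H-pyran-3-yl]propyl acetate
Product: 24 (1R,2S)-1-[(3R,4E)-6-[(1E,3E,5S)-3,5-dimethylhepta-1,3-dien-1-yl]-4-(2-oxoethylidene)-3,4-dihydro-2H-pyran-3-yl]-2-hydroxypropyl acetate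
Conditions: HF·pyridine, pyridine, THF, 0 °C
Reagents that add atoms: none
Why: Fluoride cleavage of the secondary silyl ether in a pyridine-buffered, weakly acidic medium should avoid acetyl migration from the C8 oxygen and loss of acetate, and the alcohol is oxidised at once.

Step 15
Reactants: 24 (1R,2S)-1-[(3R,4E)-6-[(1E,3E,5S)-3,5-dimethylhepta-1,3-dien-1-yl]-4-(2-oxoethylidene)-3,4-dihydro-2H-pyran-3-yl]-2-hydroxypropyl acetate
Product: 25 (1R)-1-[(3R,4E)-6-[(1E,3E,5S)-3,5-dimethylhepta-1,3-dien-1-yl]-4-(2-oxoethylidene)-3,4-dihydro-2H-pyran-3-yl]-2-oxopropyl acetate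
Conditions: Dess–Martin periodinane, pyridine, CH2Cl2, 0 → 23 °C
Reagents that add atoms: none
Why: Dess–Martin oxidation of the secondary alcohol gives the α-acetoxy methyl ketone under buffered, non-enolising conditions, so C8 should not epimerise and the enal is untouched.

Step 16
Reactants: 25 (1R)-1-[(3R,4E)-6-[(1E,3E,5S)-3,5-dimethylhepta-1,3-dien-1-yl]-4-(2-oxoethylidene)-3,4-dihydro-2H-pyran-3-yl]-2-oxopropyl acetate
Product: 26 (7R,8R,8aR)-3-[(1E,3E,5S)-3,5-dimethylhepta-1,3-dien-1-yl]-7-hydroxy-7-methyl-6-oxo-6,7,8,8a-tetrahydro-1H-isochromen-8-yl acetate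
Conditions: 2-(pentafluorophenyl)-6,7-dihydro-5H-pyrrolo[2,1-c][1,2,4]triazol-2-ium tetrafluoroborate (20 mol %), i-Pr2NEt (20 mol %), PhMe, 23 → 40 °C
Reagents that add atoms: none
Why: Proposed new method: the triazolylidene adds to the C6 aldehyde of the push–pull dienal, proton transfer gives the Breslow enaminol as an acyl-anion equivalent, and this attacks the C7 ketone before the carbene is released; the closest known reaction type is the triazolium-catalysed intramolecular aldehyde–ketone crossed benzoin that gives six-membered tertiary α-ketols, which has not been shown with a δ-alkoxy dienal as donor. The carbocycle (C4a, C5, C6, C7, C8, C8a) closes in the 6-exo-trig mode. The new C7 centre is controlled by the C8 and C8a centres through a chair-like transition state with the C8 acetoxy group, the C8a–C1 bond and the ketone methyl equatorial, which places the new hydroxyl axial and cis to the acetate (7R). The step needs acyl-anion rather than homoenolate reactivity, which the substrate secures because the β-carbon C4a is fully substituted and is the terminus of the electron-rich dienol ether, because no protic nucleophile is present and because the acceptor ketone is activated by its α-acetoxy group; the E geometry fixed in step 11 keeps C6 within reach of C7. The weak amine base is chosen to leave the acidic C8–H and C8a–H alone (epimerisation, loss of acetate), and the product, a doubly vinylogous ester, is a thermodynamic sink that should make the closure effectively irreversible.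

**Compound list**

1 | (S)-2-methylbutan-1-ol | CC[C@H](C)CO | starting material
2 | (S)-2-methylbutanal | CC[C@H](C)C=O | intermediate
3 | (2E,4S)-2,4-dimethylhex-2-enal | CC[C@H](C)/C=C(C)/C=O | intermediate
4 | trimethyl[(3E,5E,7S)-5,7-dimethylnona-3,5-dien-1-yn-1-yl]silane | CC[C@H](C)/C=C(C)/C=C/C#C[Si](C)(C)C | intermediate
5 | (3E,5E,7S)-5,7-dimethylnona-3,5-dien-1-yne | CC[C@H](C)/C=C(C)/C=C/C#C | intermediate
6 | methyl 3-hydroxypropanoate | COC(=O)CCO | starting material
7 | 3-hydroxy-N-methoxy-N-methylpropanamide | CON(C)C(=O)CCO | intermediate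
8 | lithium acetylide of 5, [(3E,5E,7S)-5,7-dimethylnona-3,5-dien-1-yn-1-yl]lithium | CC[C@H](C)/C=C(C)/C=C/C#C[Li] | intermediate
9 | chloromagnesium alkoxide of 7 | CON(C)C(=O)CCO[Mg]Cl | intermediate
10 | (6E,8E,10S)-1-hydroxy-8,10-dimethyldodeca-6,8-dien-4-yn-3-one | CC[C@H](C)/C=C(C)/C=C/C#CC(=O)CCO | intermediate
11 | 6-[(1E,3E,5S)-3,5-dimethylhepta-1,3-dien-1-yl]-2,3-dihydro-4H-pyran-4-one | CC[C@H](C)/C=C(C)/C=C/C1=CC(=O)CCO1 | intermediate
12 | ethyl (S)-lactate | CCOC(=O)[C@H](C)O | starting material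
13 | ethyl (2S)-2-[(tert-butyldimethylsilyl)oxy]propanoate | CCOC(=O)[C@H](C)O[Si](C)(C)C(C)(C)C | intermediate
14 | (2S)-2-[(tert-butyldimethylsilyl)oxy]propanal | O=C[C@H](C)O[Si](C)(C)C(C)(C)C | intermediate
15 | lithium enolate of 11 (lithium 6-dienyl-2H-pyran-4-olate) | CC[C@H](C)/C=C(C)/C=C/C1=CC(O[Li])=CCO1 | intermediate
16 | triisopropoxytitanium enolate of 11 | CC[C@H](C)/C=C(C)/C=C/C1=CC(O[Ti](OC(C)C)(OC(C)C)OC(C)C)=CCO1 | intermediate
17 | (3R)-3-[(1R,2S)-2-[(tert-butyldimethylsilyl)oxy]-1-hydroxypropyl]-6-[(1E,3E,5S)-3,5-dimethylhepta-1,3-dien-1-yl]-2,3-dihydro-4H-pyran-4-one (aldol adduct, C8a/C8 syn, C8/C7 anti) | CC[C@H](C)/C=C(C)/C=C/C1=CC(=O)[C@@H]([C@@H](O)[C@H](C)O[Si](C)(C)C(C)(C)C)CO1 | intermediate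
18 | (1R,2S)-2-[(tert-butyldimethylsilyl)oxy]-1-[(3R)-6-[(1E,3E,5S)-3,5-dimethylhepta-1,3-dien-1-yl]-4-oxo-3,4-dihydro-2H-pyran-3-yl]propyl bromoacetate | CC[C@H](C)/C=C(C)/C=C/C1=CC(=O)[C@@H]([C@@H](OC(=O)CBr)[C@H](C)O[Si](C)(C)C(C)(C)C)CO1 | intermediate
19 | (8R,8aR)-8-[(1S)-1-[(tert-butyldimethylsilyl)oxy]ethyl]-3-[(1E,3E,5S)-3,5-dimethylhepta-1,3-dien-1-yl]-4a-hydroxy-4a,5,8,8a-tetrahydro-1H,6H-pyrano[3,4-c]pyran-6-one (formed as its samarium alkoxide; C4a configuration not defined, removed in the same step) | CC[C@H](C)/C=C(C)/C=C/C1=CC2(O)CC(=O)O[C@@H]([C@H](C)O[Si](C)(C)C(C)(C)C)[C@H]2CO1 | intermediate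
20 | (8R,8aR)-8-[(1S)-1-[(tert-butyldimethylsilyl)oxy]ethyl]-3-[(1E,3E,5S)-3,5-dimethylhepta-1,3-dien-1-yl]-8,8a-dihydro-1H,6H-pyrano[3,4-c]pyran-6-one (lactone between C6 and the C8 oxygen) | CC[C@H](C)/C=C(C)/C=C/C1=CC2=CC(=O)O[C@@H]([C@H](C)O[Si](C)(C)C(C)(C)C)[C@H]2CO1 | intermediate
21 | (2E)-2-[(3R)-3-[(1R,2S)-2-[(tert-butyldimethylsilyl)oxy]-1-hydroxypropyl]-6-[(1E,3E,5S)-3,5-dimethylhepta-1,3-dien-1-yl]-2,3-dihydro-4H-pyran-4-ylidene]-N-methoxy-N-methylacetamide (present as its aluminium alkoxide; amide carbonyl cis to C8a) | CC[C@H](C)/C=C(C)/C=C/C1=C/C(=C/C(=O)N(C)OC)[C@@H]([C@@H](O)[C@H](C)O[Si](C)(C)C(C)(C)C)CO1 | intermediate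
22 | (1R,2S)-2-[(tert-butyldimethylsilyl)oxy]-1-[(3R,4E)-6-[(1E,3E,5S)-3,5-dimethylhepta-1,3-dien-1-yl]-4-{2-[methoxy(methyl)amino]-2-oxoethylidene}-3,4-dihydro-2H-pyran-3-yl]propyl acetate | CC[C@H](C)/C=C(C)/C=C/C1=C/C(=C/C(=O)N(C)OC)[C@@H]([C@@H](OC(C)=O)[C@H](C)O[Si](C)(C)C(C)(C)C)CO1 | intermediate
23 | (1R,2S)-2-[(tert-butyldimethylsilyl)oxy]-1-[(3R,4E)-6-[(1E,3E,5S)-3,5-dimethylhepta-1,3-dien-1-yl]-4-(2-oxoethylidene)-3,4-dihydro-2H-pyran-3-yl]propyl acetate | CC[C@H](C)/C=C(C)/C=C/C1=C/C(=C/C=O)[C@@H]([C@@H](OC(C)=O)[C@H](C)O[Si](C)(C)C(C)(C)C)CO1 | intermediate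
24 | (1R,2S)-1-[(3R,4E)-6-[(1E,3E,5S)-3,5-dimethylhepta-1,3-dien-1-yl]-4-(2-oxoethylidene)-3,4-dihydro-2H-pyran-3-yl]-2-hydroxypropyl acetate | CC[C@H](C)/C=C(C)/C=C/C1=C/C(=C/C=O)[C@@H]([C@@H](OC(C)=O)[C@H](C)O)CO1 | intermediate
25 | (1R)-1-[(3R,4E)-6-[(1E,3E,5S)-3,5-dimethylhepta-1,3-dien-1-yl]-4-(2-oxoethylidene)-3,4-dihydro-2H-pyran-3-yl]-2-oxopropyl acetate (C6–C7 seco keto enal, aldehyde cis to C8a) | CC[C@H](C)/C=C(C)/C=C/C1=C/C(=C/C=O)[C@@H]([C@@H](OC(C)=O)C(C)=O)CO1 | intermediate
26 | (7R,8R,8aR)-3-[(1E,3E,5S)-3,5-dimethylhepta-1,3-dien-1-yl]-7-hydroxy-7-methyl-6-oxo-6,7,8,8a-tetrahydro-1H-isochromen-8-yl acetate | CC[C@H](C)/C=C(C)/C=C/C1=CC2=CC(=O)[C@](C)(O)[C@H](OC(C)=O)[C@H]2CO1 | target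

**Step count and risks**

Total step count: 16. Longest linear sequence: 13 steps (steps 1, 2, 3, 5, 6, 9, 10, 11, 12, 13, 14, 15, 16).

Steps most likely to fail:

1. Step 16 (the step carrying the new method). The carbene adduct may react through its homoenolate form (β-protonation and loss of the catalyst as an acyl azolium). The amine base may also start loss of acetate from C8 or an aldol attack of the C8 enolate on C6, or the attack on C7 may show low facial selectivity. Fallback with known chemistry, setting out from 25 and returning to the route at 26: intramolecular pinacol coupling of the keto aldehyde with divalent vanadium (VCl3(THF)3, Zn, CH2Cl2, 23 °C). This reductant engages the conjugated aldehyde but should be too weak to cleave the α-acetoxy ketone, and it should join C6 and C7 as the 6,7-diol acetate F1. Dess–Martin oxidation of the secondary allylic C6 hydroxyl of F1, beside the tertiary C7 hydroxyl, then gives 26.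

2. Step 9. The addition may run with anti instead of syn simple diastereoselection or with incomplete Felkin control, or the silyl group may migrate within the aldolate. Fallback, setting out from 11 and returning at 17: trapping the lithium enolate of 11 with Me3SiCl gives the silyl dienol ether F2. Its BF3·OEt2-mediated Mukaiyama aldol addition to 14 (CH2Cl2, −78 °C) passes through an open transition state, in which Felkin attack and the antiperiplanar arrangement are expected to favour the same adduct, isolated as 17 after mild acidic work-up.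

3. Step 11. Protonation of the samarium enolate (simple debromination to the acetate) may outrun its addition to the poorly electrophilic vinylogous-ester carbonyl, or the dehydration may run toward C8a. Fallback, setting out from 17 and returning at 20: esterification of 17 with diethylphosphonoacetic acid (DCC, DMAP, CH2Cl2) gives the phosphonoacetate F3. Its intramolecular Horner–Wadsworth–Emmons reaction under Masamune–Roush conditions (LiCl, i-Pr2NEt, MeCN) forms the C4a=C5 bond and lactone 20 directly.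

Further compounds
F1 | step 16 | 3-[(1E,3E,5S)-3,5-dimethylhepta-1,3-dien-1-yl]-6,7-dihydroxy-7-methyl-6,7,8,8a-tetrahydro-1H-isochromen-8-yl acetate, configured at C7, C8 and C8a as in 26, C6 not defined | CC[C@H](C)/C=C(C)/C=C/C1=CC2=CC(O)[C@](C)(O)[C@H](OC(C)=O)[C@H]2CO1
F2 | step 9 | {[6-[(1E,3E,5S)-3,5-dimethylhepta-1,3-dien-1-yl]-2H-pyran-4-yl]oxy}trimethylsilane | CC[C@H](C)/C=C(C)/C=C/C1=CC(O[Si](C)(C)C)=CCO1
F3 | step 11 | (1R,2S)-2-[(tert-butyldimethylsilyl)oxy]-1-[(3R)-6-[(1E,3E,5S)-3,5-dimethylhepta-1,3-dien-1-yl]-4-oxo-3,4-dihydro-2H-pyran-3-yl]propyl (diethoxyphosphoryl)acetate | CC[C@H](C)/C=C(C)/C=C/C1=CC(=O)[C@@H]([C@@H](OC(=O)CP(=O)(OCC)OCC)[C@H](C)O[Si](C)(C)C(C)(C)C)CO1
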